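**Retrosynthetic overview**
1. Last bond: C13–C14 by Suzuki–Miyaura coupling of alkenylboronate 23 (C1–C13) with alkenyl iodide 43 (C14–C24); the C17 ketone and C24 aldehyde are then unmasked together by desilylation and double oxidation.
2. C7–C8 by Stille coupling of lactone stannane 22 with the iodide/boronate linchpin 12; the lactone ring comes from anti-crotylboration, acryloylation and ring-closing metathesis.
3. The oxolane ring is closed by a palladium-catalysed alkoxycarbonylative cyclisation of alkenol 32 (O–C22 bond, C22 stereocentre, C24 carbon in one step); 32 comes from a lactate-ketone anti-aldol; C16/C17 come from a chiral allenylindium addition.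
4. C10 and C20 both come from (S)-3-bromo-2-methylpropan-1-ol through the common bromide 2.
5. Ring order: lactone (step 12) and oxolane (step 21) are built in separate branches before the two fragment unions.

Assumption: the target is made exactly as the SMILES is written, i.e. 4,5-trans lactone (4S,5R) and 10R,16R,18R,19R,20R,22R; locants C1 (lactone C=O) to C24 (CHO) are used below. The reagent antipodes in steps 8, 20, 24 and 26 were assigned from the accepted transition-state models, and the ligand antipode in step 21 is left to screening.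

**Step 1**
Reactants: 1 (S)-3-bromo-2-methylpropan-1-ol
Product: 2 (S)-(3-bromo-2-methylpropoxy)(tert-butyl)dimethylsilane
Conditions: TBSCl, imidazole, CH2Cl2, 0 °C → rt
Reagents that add atoms: tert-butyldimethylsilyl chloride, CC(C)(C)[Si](C)(C)Cl
Why: Routine O-silylation of the primary alcohol; the chiral-pool stereocentre (later C10 in one branch, C20 in the other) is untouched.

**Step 2**
Reactants: 2 (S)-(3-bromo-2-methylpropoxy)(tert-butyl)dimethylsilane
Product: 3 (R)-tert-butyldimethyl[(2-methylpent-4-yn-1-yl)oxy]silane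
Conditions: LiC≡CH·H2NCH2CH2NH2, DMSO, rt
Reagents that add atoms: lithium acetylide–ethylenediamine complex, [Li+].[C-]#C.NCCN
Why: SN2 alkynylation of the primary bromide in a dipolar aprotic solvent; no bond to the stereocentre is broken (the descriptor changes only through CIP priorities).

**Step 3**
Reactants: 3 (R)-tert-butyldimethyl[(2-methylpent-4-yn-1-yl)oxy]silane
Product: 4 (R)-2-methylpent-4-yn-1-ol
Conditions: Bu4NF, THF, 0 °C → rt
Reagents that add atoms: none
Why: Fluoride-mediated desilylation of the primary silyl ether.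

**Step 4**
Reactants: 4 (R)-2-methylpent-4-yn-1-ol
Product: 5 (R)-2-methylpent-4-ynal
Conditions: Dess–Martin periodinane, CH2Cl2, 0 °C; used at once as a solution
Reagents that add atoms: none
Why: Dess–Martin oxidation under non-basic conditions gives the volatile aldehyde without epimerising the α-stereocentre.

**Step 5**
Reactants: 6 1-bromopropane
Product: 7 propyltriphenylphosphonium bromide
Conditions: PPh3, toluene, reflux
Reagents that add atoms: triphenylphosphine, c1ccc(cc1)P(c1ccccc1)c1ccccc1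
Why: SN2 quaternisation of the phosphine.

**Step 6**
Reactants: 7 propyltriphenylphosphonium bromide; 5 (R)-2-methylpent-4-ynal
Product: 11 (3Z,5R)-3-iodo-5-methyloct-3-en-7-yne, via propylidenetriphenylphosphorane 8 (not isolated), via (1-iodopropyl)triphenylphosphonium iodide 9 (not isolated), via (1-iodopropylidene)triphenylphosphorane 10 (not isolated)
Conditions: n-BuLi, THF, 0 °C; I2, −78 °C; NaN(SiMe3)2, −78 °C; then 5, −78 → −20 °C
Reagents that add atoms: iodine, [I][I]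
Why: Stork–Zhao-type Wittig olefination with the α-iodo ylide is Z-selective (iodine cis to C10), which fixes the 8Z geometry of the trisubstituted alkene.

**Step 7**
Reactants: 11 (3Z,5R)-3-iodo-5-methyloct-3-en-7-yne
Product: 12 2-[(1E,4R,5Z)-6-iodo-4-methylocta-1,5-dien-1-yl]-4,4,5,5-tetramethyl-1,3,2-dioxaborolane
Conditions: pinacolborane, Cp2Zr(H)Cl (10 mol %), Et3N (10 mol %), CH2Cl2, 40 °C
Reagents that add atoms: pinacolborane, CC1(C)OBOC1(C)C
Why: Zirconium-catalysed syn-hydroboration of the terminal alkyne gives the (E)-alkenylboronate (12E) and leaves the alkenyl iodide alone.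

**Step 8**
Reactants: 13 3-(trimethylsilyl)prop-2-ynal; 14 (E)-but-2-ene
Product: 17 (3S,4S)-4-methyl-1-(trimethylsilyl)hex-5-en-1-yn-3-ol, via (E)-but-2-en-1-ylpotassium 15 (not isolated), via (E)-crotylbis(isopinocampheyl)borane 16 (not isolated)
Conditions: 14, n-BuLi, KOt-Bu, THF, −78 → −45 °C; (−)-Ipc2BOMe [from (+)-α-pinene], −78 °C; BF3·OEt2; 13, −78 °C; then NaOH, H2O2
Reagents that add atoms: none
Why: Brown crotylboration: the (E)-crotylborane reacts through a chair transition state to give the 3,4-anti product, and the (+)-α-pinene-derived ligands direct attack to the Si face of the ynal, which sets C5 and C4 (the trans-lactone relationship).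

**Step 9**
Reactants: 17 (3S,4S)-4-methyl-1-(trimethylsilyl)hex-5-en-1-yn-3-ol
Product: 18 (3S,4S)-4-methylhex-5-en-1-yn-3-ol
Conditions: K2CO3 (0.2 equiv), MeOH, 0 °C
Reagents that add atoms: none
Why: Base-catalysed methanolysis of the alkynyl–silicon bond.

**Step 10**
Reactants: 18 (3S,4S)-4-methylhex-5-en-1-yn-3-ol
Product: 19 (1E,3S,4S)-4-methyl-1-(tributylstannyl)hexa-1,5-dien-3-ol
Conditions: Bu3SnH, PdCl2(PPh3)2 (2 mol %), THF, 0 °C
Reagents that add atoms: tributyltin hydride, CCCC[SnH](CCCC)CCCC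
Why: Palladium-catalysed syn-hydrostannation of the terminal propargylic alcohol places tin at the terminus and gives the (E)-alkenylstannane (6E); the terminal alkene does not react.

**Step 11**
Reactants: 19 (1E,3S,4S)-4-methyl-1-(tributylstannyl)hexa-1,5-dien-3-ol; 20 acryloyl chloride
Product: 21 (1E,3S,4S)-4-methyl-1-(tributylstannyl)hexa-1,5-dien-3-yl prop-2-enoate
Conditions: i-Pr2NEt, CH2Cl2, −78 → 0 °C
Reagents that add atoms: none
Why: O-acylation of the secondary alcohol under basic, acid-free conditions that spare the alkenylstannane.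

**Step 12**
Reactants: 21 (1E,3S,4S)-4-methyl-1-(tributylstannyl)hexa-1,5-dien-3-yl prop-2-enoate
Product: 22 (5S,6S)-5-methyl-6-[(E)-2-(tributylstannyl)ethenyl]-5,6-dihydro-2H-pyran-2-one
Conditions: second-generation Grubbs catalyst RuCl2(=CHPh)(PCy3)(H2IMes) (5 mol %), CH2Cl2, 40 °C
Reagents that add atoms: none
Why: Ring-closing metathesis between the acrylate and the terminal vinyl group closes the six-membered lactone; the hindered internal stannyl alkene stays out and no stereocentre is touched.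

**Step 13**
Reactants: 22 (5S,6S)-5-methyl-6-[(E)-2-(tributylstannyl)ethenyl]-5,6-dihydro-2H-pyran-2-one; 12 2-[(1E,4R,5Z)-6-iodo-4-methylocta-1,5-dien-1-yl]-4,4,5,5-tetramethyl-1,3,2-dioxaborolane
Product: 23 (5S,6R)-6-[(1E,3Z,5R,7E)-3-ethyl-5-methyl-8-(4,4,5,5-tetramethyl-1,3,2-dioxaborolan-2-yl)octa-1,3,7-trien-1-yl]-5-methyl-5,6-dihydro-2H-pyran-2-one
Conditions: PdCl2(MeCN)2 (5 mol %), DMF, rt, dark
Reagents that add atoms: none
Why: Stille coupling at the alkenyl iodide with retention at both partners forms C7–C8 and the (6E,8Z)-diene; the pinacol boronate is inert without base.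

**Step 14**
Reactants: 2 (S)-(3-bromo-2-methylpropoxy)(tert-butyl)dimethylsilane
Product: 24 (R)-tert-butyl[(2,4-dimethylpent-4-en-1-yl)oxy]dimethylsilane
Conditions: isopropenylmagnesium bromide, CuI (10 mol %), THF, 0 °C → rt
Reagents that add atoms: isopropenylmagnesium bromide, CC(=C)[Mg]Br
Why: Copper-catalysed coupling of the alkenyl Grignard reagent with the primary bromide installs C22 and its alkene without touching the stereocentre.

**Step 15**
Reactants: 24 (R)-tert-butyl[(2,4-dimethylpent-4-en-1-yl)oxy]dimethylsilane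
Product: 25 (R)-2,4-dimethylpent-4-en-1-ol
Conditions: Bu4NF, THF, 0 °C → rt
Reagents that add atoms: none
Why: Fluoride-mediated desilylation.

**Step 16**
Reactants: 25 (R)-2,4-dimethylpent-4-en-1-ol
Product: 26 (R)-2,4-dimethylpent-4-enal
Conditions: Dess–Martin periodinane, CH2Cl2, 0 °C; used at once as a solution
Reagents that add atoms: none
Why: Dess–Martin oxidation without base keeps the α-stereocentre (C20) intact.

**Step 17**
Reactants: 27 ethyl (S)-lactate
Product: 28 (S)-2-hydroxy-N-methoxy-N-methylpropanamide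
Conditions: MeNH(OMe)·HCl, i-PrMgCl, THF, −20 → 0 °C
Reagents that add atoms: N,O-dimethylhydroxylamine hydrochloride, CNOC.Cl
Why: Aminolysis of the ester by the magnesium amide gives the Weinreb amide with the lactate stereocentre retained.

**Step 18**
Reactants: 28 (S)-2-hydroxy-N-methoxy-N-methylpropanamide
Product: 29 (S)-2-hydroxypentan-3-one
Conditions: EtMgBr (3 equiv), THF, 0 °C → rt
Reagents that add atoms: ethylmagnesium bromide, CC[Mg]Br
Why: Weinreb ketone synthesis; the chelated tetrahedral intermediate stops the addition at the ketone.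

**Step 19**
Reactants: 29 (S)-2-hydroxypentan-3-one
Product: 30 (S)-3-oxopentan-2-yl benzoate
Conditions: Bz2O, DMAP (cat.), i-Pr2NEt, CH2Cl2, rt
Reagents that add atoms: benzoic anhydride, O=C(OC(=O)c1ccccc1)c1ccccc1
Why: O-benzoylation installs the group that controls the enolate face in the next step.

**Step 20**
Reactants: 30 (S)-3-oxopentan-2-yl benzoate; 26 (R)-2,4-dimethylpent-4-enal
Product: 32 (2S,4R,5R,6R)-5-hydroxy-4,6,8-trimethyl-3-oxonon-8-en-2-yl benzoate, via dicyclohexylboron (E)-enolate 31 (not isolated)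
Conditions: Cy2BCl, Me2NEt, Et2O, −78 → 0 °C; 26, −78 → −20 °C; then H2O2, MeOH, pH 7 buffer
Reagents that add atoms: none
Why: Paterson anti-aldol: the (E)-boron enolate reacts through a chair transition state (C18/C19 anti) and the α′-benzoyloxy stereocentre directs the aldehyde to one enolate face (C18 R), overriding the Felkin preference of 26 to give the anti,anti C18–C19–C20 triad.

**Step 21**
Reactants: 32 (2S,4R,5R,6R)-5-hydroxy-4,6,8-trimethyl-3-oxonon-8-en-2-yl benzoate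
Product: 33 methyl 2-[(2R,4R,5R)-5-[(2R,4S)-4-(benzoyloxy)-3-oxopentan-2-yl]-2,4-dimethyloxolan-2-yl]acetate
Conditions: Pd(O2CCF3)2 (10 mol %), chiral 2,2'-bis(4-benzyloxazolin-2-yl)-1,1'-binaphthyl ligand (12 mol %, antipode fixed by screening), p-benzoquinone (2 equiv), CO (1 atm), MeOH–CH2Cl2, rt
Reagents that add atoms: carbon monoxide, [C-]#[O+]; methanol, CO
Why: Proposed new method: a cationic divalent palladium centre held by the chiral bis(oxazoline) binds the C19 hydroxyl and the 1,1-disubstituted alkene, 5-exo oxypalladation gives a C23–Pd species that has no β-hydrogen because C22 is fully substituted, CO insertion and methanolysis release the ester and zerovalent palladium that benzoquinone reoxidises, and the ligand rather than the substrate selects the alkene face, so the step closes the oxolane ring, sets C22 (R) (CH2CO2Me cis to the C20 methyl) and adds C24; the closest known reaction type is the intramolecular alkoxycarbonylation of alkenols and the enantioselective Wacker cyclisation–carbonylation of alkenyl phenols to chromans, not yet shown for an aliphatic secondary alcohol with catalyst-controlled diastereoselection at a fully substituted ether carbon.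

**Step 22**
Reactants: 33 methyl 2-[(2R,4R,5R)-5-[(2R,4S)-4-(benzoyloxy)-3-oxopentan-2-yl]-2,4-dimethyloxolan-2-yl]acetate
Product: 34 (2S,3RS,4S)-4-[(2R,3R,5R)-5-(2-hydroxyethyl)-3,5-dimethyloxolan-2-yl]pentane-2,3-diol
Conditions: LiBH4, THF–MeOH, 0 °C → rt
Reagents that add atoms: none
Why: One hydride reduction takes the ketone, the benzoate and the methyl ester to the triol; the new C17 carbinol is a mixture that does not matter because that carbon becomes the aldehyde next.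

**Step 23**
Reactants: 34 (2S,3RS,4S)-4-[(2R,3R,5R)-5-(2-hydroxyethyl)-3,5-dimethyloxolan-2-yl]pentane-2,3-diol
Product: 35 (2R)-2-[(2R,3R,5R)-5-(2-hydroxyethyl)-3,5-dimethyloxolan-2-yl]propanal
Conditions: NaIO4, MeOH–pH 7 buffer, 0 °C
Reagents that add atoms: none
Why: Glycol cleavage of the vicinal diol gives the C17 aldehyde under neutral conditions, so C18 is not epimerised and the primary alcohol is untouched.

**Step 24**
Reactants: 36 pent-3-yn-2-one
Product: 37 (S)-pent-3-yn-2-ol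
Conditions: RuCl[(S,S)-TsDPEN](p-cymene) (1 mol %), i-PrOH, rt
Reagents that add atoms: none
Why: Noyori asymmetric transfer hydrogenation of the ynone; the (S,S)-catalyst delivers hydride to the face that gives the (S)-propargylic alcohol.

**Step 25**
Reactants: 37 (S)-pent-3-yn-2-ol
Product: 38 (S)-pent-3-yn-2-yl methanesulfonate
Conditions: MsCl, Et3N, CH2Cl2, −78 °C
Reagents that add atoms: methanesulfonyl chloride, CS(Cl)(=O)=O
Why: O-sulfonylation with retention at carbon.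

**Step 26**
Reactants: 38 (S)-pent-3-yn-2-yl methanesulfonate; 35 (2R)-2-[(2R,3R,5R)-5-(2-hydroxyethyl)-3,5-dimethyloxolan-2-yl]propanal
Product: 40 (2S,3R,4R)-2-[(2R,3R,5R)-5-(2-hydroxyethyl)-3,5-dimethyloxolan-2-yl]-4-methylhept-5-yn-3-ol, via (aR)-allenylindium reagent 39 (not isolated)
Conditions: Pd(dppf)Cl2 (5 mol %), InI (1.5 equiv), THF–DMPU (3:1), rt
Reagents that add atoms: none
Why: Marshall propargylation: anti SN2′ oxidative addition of zerovalent palladium and transmetalation to indium give the (aR)-allenylindium, which adds through a cyclic SE2′ transition state to give the 16,17-anti adduct with C16 (R); this is matched with the Felkin preference of 35 (C17–OH syn to the C18 methyl), and the reagent tolerates the free primary alcohol.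

**Step 27**
Reactants: 40 (2S,3R,4R)-2-[(2R,3R,5R)-5-(2-hydroxyethyl)-3,5-dimethyloxolan-2-yl]-4-methylhept-5-yn-3-ol
Product: 41 triethyl{2-[(2R,4R,5R)-2,4-dimethyl-5-[(2R,3R,4R)-4-methyl-3-(triethylsilyloxy)hept-5-yn-2-yl]oxolan-2-yl]ethoxy}silane
Conditions: TESOTf (2.5 equiv), 2,6-lutidine, CH2Cl2, −78 → 0 °C
Reagents that add atoms: triethylsilyl trifluoromethanesulfonate, CC[Si](CC)(CC)OS(=O)(=O)C(F)(F)F
Why: Silylation of both hydroxyls with one protecting group that is removed in a single late step.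

**Step 28**
Reactants: 41 triethyl{2-[(2R,4R,5R)-2,4-dimethyl-5-[(2R,3R,4R)-4-methyl-3-(triethylsilyloxy)hept-5-yn-2-yl]oxolan-2-yl]ethoxy}silane
Product: 43 triethyl{2-[(2R,4R,5R)-5-[(2R,3R,4R,5E)-6-iodo-4-methyl-3-(triethylsilyloxy)hept-5-en-2-yl]-2,4-dimethyloxolan-2-yl]ethoxy}silane, via alkenylzirconocene chloride 42 (not isolated)
Conditions: Cp2Zr(H)Cl (2.5 equiv), THF, 50 °C; then I2, 0 °C
Reagents that add atoms: iodine, [I][I]
Why: Syn-hydrozirconation of the methyl alkyne, equilibrated so that zirconium sits on the less hindered C14, followed by iodinolysis with retention gives the (E)-iodoalkene that carries the 14E geometry.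

**Step 29**
Reactants: 23 (5S,6R)-6-[(1E,3Z,5R,7E)-3-ethyl-5-methyl-8-(4,4,5,5-tetramethyl-1,3,2-dioxaborolan-2-yl)octa-1,3,7-trien-1-yl]-5-methyl-5,6-dihydro-2H-pyran-2-one; 43 triethyl{2-[(2R,4R,5R)-5-[(2R,3R,4R,5E)-6-iodo-4-methyl-3-(triethylsilyloxy)hept-5-en-2-yl]-2,4-dimethyloxolan-2-yl]ethoxy}silane
Product: 44 (5S,6R)-6-[(1E,3Z,5R,7E,9E,11R,12R,13R)-13-[(2R,3R,5R)-3,5-dimethyl-5-[2-(triethylsilyloxy)ethyl]oxolan-2-yl]-3-ethyl-5,9,11-trimethyl-12-(triethylsilyloxy)tetradeca-1,3,7,9-tetraen-1-yl]-5-methyl-5,6-dihydro-2H-pyran-2-one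
Conditions: Pd(PPh3)4 (10 mol %), TlOEt (1.5 equiv), THF–H2O (3:1), rt
Reagents that add atoms: none
Why: Suzuki–Miyaura coupling with retention at both alkenyl partners forms C13–C14 and the (12E,14E)-diene; the fast thallium-base variant at room temperature is chosen to spare the lactone.

**Step 30**
Reactants: 44 (5S,6R)-6-[(1E,3Z,5R,7E,9E,11R,12R,13R)-13-[(2R,3R,5R)-3,5-dimethyl-5-[2-(triethylsilyloxy)ethyl]oxolan-2-yl]-3-ethyl-5,9,11-trimethyl-12-(triethylsilyloxy)tetradeca-1,3,7,9-tetraen-1-yl]-5-methyl-5,6-dihydro-2H-pyran-2-one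
Product: 45 (5S,6R)-6-[(1E,3Z,5R,7E,9E,11R,12R,13S)-3-ethyl-12-hydroxy-13-[(2R,3R,5R)-5-(2-hydroxyethyl)-3,5-dimethyloxolan-2-yl]-5,9,11-trimethyltetradeca-1,3,7,9-tetraen-1-yl]-5-methyl-5,6-dihydro-2H-pyran-2-one
Conditions: HF·pyridine, pyridine, THF, 0 °C → rt
Reagents that add atoms: none
Why: Buffered fluoride removes both triethylsilyl ethers without opening the lactone or moving the dienes.

**Step 31**
Reactants: 45 (5S,6R)-6-[(1E,3Z,5R,7E,9E,11R,12R,13S)-3-ethyl-12-hydroxy-13-[(2R,3R,5R)-5-(2-hydroxyethyl)-3,5-dimethyloxolan-2-yl]-5,9,11-trimethyltetradeca-1,3,7,9-tetraen-1-yl]-5-methyl-5,6-dihydro-2H-pyran-2-one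
Product: 46 2-[(2R,4R,5R)-5-[(2R,4R,5E,7E,10R,11Z,13E)-12-ethyl-4,6,10-trimethyl-14-[(2R,3S)-3-methyl-6-oxo-3,6-dihydro-2H-pyran-2-yl]-3-oxotetradeca-5,7,11,13-tetraen-2-yl]-2,4-dimethyloxolan-2-yl]acetaldehyde
Conditions: Dess–Martin periodinane (3 equiv), NaHCO3, CH2Cl2, 0 °C → rt
Reagents that add atoms: none
Why: A double Dess–Martin oxidation forms the C17 ketone and the C24 aldehyde last, under buffered non-basic conditions, so C16 and C18 do not epimerise and neither β-alkoxy carbonyl eliminates.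

**Compound list**
1 | (S)-3-bromo-2-methylpropan-1-ol | C[C@@H](CO)CBr | starting material
2 | (S)-(3-bromo-2-methylpropoxy)(tert-butyl)dimethylsilane | C[C@@H](CO[Si](C)(C)C(C)(C)C)CBr | intermediate
3 | (R)-tert-butyldimethyl[(2-methylpent-4-yn-1-yl)oxy]silane | C[C@@H](CO[Si](C)(C)C(C)(C)C)CC#C | intermediate
4 | (R)-2-methylpent-4-yn-1-ol | C[C@@H](CO)CC#C | intermediate
5 | (R)-2-methylpent-4-ynal | C[C@@H](C=O)CC#C | intermediate
6 | 1-bromopropane | CCCBr | starting material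
7 | propyltriphenylphosphonium bromide | CCC[P+](c1ccccc1)(c1ccccc1)c1ccccc1.[Br-] | intermediate
8 | propylidenetriphenylphosphorane | CCC=P(c1ccccc1)(c1ccccc1)c1ccccc1 | intermediate
9 | (1-iodopropyl)triphenylphosphonium iodide | CCC(I)[P+](c1ccccc1)(c1ccccc1)c1ccccc1.[I-] | intermediate
10 | (1-iodopropylidene)triphenylphosphorane | CCC(I)=P(c1ccccc1)(c1ccccc1)c1ccccc1 | intermediate
11 | (3Z,5R)-3-iodo-5-methyloct-3-en-7-yne | CC/C(I)=C/[C@H](C)CC#C | intermediate
12 | 2-[(1E,4R,5Z)-6-iodo-4-methylocta-1,5-dien-1-yl]-4,4,5,5-tetramethyl-1,3,2-dioxaborolane | CC/C(I)=C/[C@H](C)C/C=C/B1OC(C)(C)C(C)(C)O1 | intermediate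
13 | 3-(trimethylsilyl)prop-2-ynal | C[Si](C)(C)C#CC=O | starting material
14 | (E)-but-2-ene | C/C=C/C | starting material
15 | (E)-but-2-en-1-ylpotassium | C/C=C/C[K] | intermediate
16 | (E)-crotylbis(isopinocampheyl)borane, both isopinocampheyl groups from (+)-α-pinene | C/C=C/CB([C@@H]1C[C@@H]2C[C@H]([C@H]1C)C2(C)C)[C@@H]1C[C@@H]2C[C@H]([C@H]1C)C2(C)C | intermediate
17 | (3S,4S)-4-methyl-1-(trimethylsilyl)hex-5-en-1-yn-3-ol | C[Si](C)(C)C#C[C@@H](O)[C@@H](C)C=C | intermediate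
18 | (3S,4S)-4-methylhex-5-en-1-yn-3-ol | C#C[C@@H](O)[C@@H](C)C=C | intermediate
19 | (1E,3S,4S)-4-methyl-1-(tributylstannyl)hexa-1,5-dien-3-ol | CCCC[Sn](CCCC)(CCCC)/C=C/[C@@H](O)[C@@H](C)C=C | intermediate
20 | acryloyl chloride | C=CC(Cl)=O | starting material
21 | (1E,3S,4S)-4-methyl-1-(tributylstannyl)hexa-1,5-dien-3-yl prop-2-enoate | CCCC[Sn](CCCC)(CCCC)/C=C/[C@@H](OC(=O)C=C)[C@@H](C)C=C | intermediate
22 | (5S,6S)-5-methyl-6-[(E)-2-(tributylstannyl)ethenyl]-5,6-dihydro-2H-pyran-2-one | CCCC[Sn](CCCC)(CCCC)/C=C/[C@H]1OC(=O)C=C[C@@H]1C | intermediate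
23 | (5S,6R)-6-[(1E,3Z,5R,7E)-3-ethyl-5-methyl-8-(4,4,5,5-tetramethyl-1,3,2-dioxaborolan-2-yl)octa-1,3,7-trien-1-yl]-5-methyl-5,6-dihydro-2H-pyran-2-one | CCC(=C/[C@H](C)C/C=C/B1OC(C)(C)C(C)(C)O1)/C=C/[C@H]1OC(=O)C=C[C@@H]1C | intermediate
24 | (R)-tert-butyl[(2,4-dimethylpent-4-en-1-yl)oxy]dimethylsilane | C[C@@H](CO[Si](C)(C)C(C)(C)C)CC(C)=C | intermediate
25 | (R)-2,4-dimethylpent-4-en-1-ol | C[C@@H](CO)CC(C)=C | intermediate
26 | (R)-2,4-dimethylpent-4-enal | C[C@@H](C=O)CC(C)=C | intermediate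
27 | ethyl (S)-lactate | CCOC(=O)[C@H](C)O | starting material
28 | (S)-2-hydroxy-N-methoxy-N-methylpropanamide | CON(C)C(=O)[C@H](C)O | intermediate
29 | (S)-2-hydroxypentan-3-one | CCC(=O)[C@H](C)O | intermediate
30 | (S)-3-oxopentan-2-yl benzoate | CCC(=O)[C@H](C)OC(=O)c1ccccc1 | intermediate
31 | (2S,3E)-3-[(dicyclohexylboranyl)oxy]pent-3-en-2-yl benzoate | C/C=C(/OB(C1CCCCC1)C1CCCCC1)[C@H](C)OC(=O)c1ccccc1 | intermediate
32 | (2S,4R,5R,6R)-5-hydroxy-4,6,8-trimethyl-3-oxonon-8-en-2-yl benzoate | C[C@H](OC(=O)c1ccccc1)C(=O)[C@H](C)[C@H](O)[C@H](C)CC(C)=C | intermediate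
33 | methyl 2-[(2R,4R,5R)-5-[(2R,4S)-4-(benzoyloxy)-3-oxopentan-2-yl]-2,4-dimethyloxolan-2-yl]acetate | C[C@H](OC(=O)c1ccccc1)C(=O)[C@H](C)[C@@H]1O[C@@](C)(CC(=O)OC)C[C@H]1C | intermediate
34 | (2S,3RS,4S)-4-[(2R,3R,5R)-5-(2-hydroxyethyl)-3,5-dimethyloxolan-2-yl]pentane-2,3-diol | C[C@H](O)C(O)[C@H](C)[C@@H]1O[C@@](C)(CCO)C[C@H]1C | intermediate
35 | (2R)-2-[(2R,3R,5R)-5-(2-hydroxyethyl)-3,5-dimethyloxolan-2-yl]propanal | O=C[C@H](C)[C@@H]1O[C@@](C)(CCO)C[C@H]1C | intermediate
36 | pent-3-yn-2-one | CC#CC(C)=O | starting material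
37 | (S)-pent-3-yn-2-ol | CC#C[C@H](C)O | intermediate
38 | (S)-pent-3-yn-2-yl methanesulfonate | CC#C[C@H](C)OS(C)(=O)=O | intermediate
39 | (aR)-iodo(methanesulfonato)(penta-2,3-dien-2-yl)indium | CC([In](I)OS(C)(=O)=O)=[C@@]=C([H])C | intermediate
40 | (2S,3R,4R)-2-[(2R,3R,5R)-5-(2-hydroxyethyl)-3,5-dimethyloxolan-2-yl]-4-methylhept-5-yn-3-ol | CC#C[C@@H](C)[C@@H](O)[C@H](C)[C@@H]1O[C@@](C)(CCO)C[C@H]1C | intermediate
41 | triethyl{2-[(2R,4R,5R)-2,4-dimethyl-5-[(2R,3R,4R)-4-methyl-3-(triethylsilyloxy)hept-5-yn-2-yl]oxolan-2-yl]ethoxy}silane | CC#C[C@@H](C)[C@@H](O[Si](CC)(CC)CC)[C@H](C)[C@@H]1O[C@@](C)(CCO[Si](CC)(CC)CC)C[C@H]1C | intermediate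
42 | chlorobis(cyclopentadienyl){(2E,4R,5R,6R)-6-[(2R,3R,5R)-3,5-dimethyl-5-[2-(triethylsilyloxy)ethyl]oxolan-2-yl]-4-methyl-5-(triethylsilyloxy)hept-2-en-2-yl}zirconium | Cl[Zr](C1C=CC=C1)(C1C=CC=C1)/C(C)=C/[C@@H](C)[C@@H](O[Si](CC)(CC)CC)[C@H](C)[C@@H]1O[C@@](C)(CCO[Si](CC)(CC)CC)C[C@H]1C | intermediate
43 | triethyl{2-[(2R,4R,5R)-5-[(2R,3R,4R,5E)-6-iodo-4-methyl-3-(triethylsilyloxy)hept-5-en-2-yl]-2,4-dimethyloxolan-2-yl]ethoxy}silane | I/C(C)=C/[C@@H](C)[C@@H](O[Si](CC)(CC)CC)[C@H](C)[C@@H]1O[C@@](C)(CCO[Si](CC)(CC)CC)C[C@H]1C | intermediate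
44 | (5S,6R)-6-[(1E,3Z,5R,7E,9E,11R,12R,13R)-13-[(2R,3R,5R)-3,5-dimethyl-5-[2-(triethylsilyloxy)ethyl]oxolan-2-yl]-3-ethyl-5,9,11-trimethyl-12-(triethylsilyloxy)tetradeca-1,3,7,9-tetraen-1-yl]-5-methyl-5,6-dihydro-2H-pyran-2-one | CCC(=C/[C@H](C)C/C=C/C(C)=C/[C@@H](C)[C@@H](O[Si](CC)(CC)CC)[C@H](C)[C@@H]1O[C@@](C)(CCO[Si](CC)(CC)CC)C[C@H]1C)/C=C/[C@H]1OC(=O)C=C[C@@H]1C | intermediate
45 | (5S,6R)-6-[(1E,3Z,5R,7E,9E,11R,12R,13S)-3-ethyl-12-hydroxy-13-[(2R,3R,5R)-5-(2-hydroxyethyl)-3,5-dimethyloxolan-2-yl]-5,9,11-trimethyltetradeca-1,3,7,9-tetraen-1-yl]-5-methyl-5,6-dihydro-2H-pyran-2-one | CCC(=C/[C@H](C)C/C=C/C(C)=C/[C@@H](C)[C@@H](O)[C@H](C)[C@@H]1O[C@@](C)(CCO)C[C@H]1C)/C=C/[C@H]1OC(=O)C=C[C@@H]1C | intermediate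
46 | 2-[(2R,4R,5R)-5-[(2R,4R,5E,7E,10R,11Z,13E)-12-ethyl-4,6,10-trimethyl-14-[(2R,3S)-3-methyl-6-oxo-3,6-dihydro-2H-pyran-2-yl]-3-oxotetradeca-5,7,11,13-tetraen-2-yl]-2,4-dimethyloxolan-2-yl]acetaldehyde | CCC(=C/[C@H](C)C/C=C/C(C)=C/[C@@H](C)C(=O)[C@H](C)[C@@H]1O[C@@](C)(CC=O)C[C@H]1C)/C=C/[C@H]1OC(=O)C=C[C@@H]1C | target

**Totals**
Total step count: 31. Longest linear sequence: 14 steps (1, 14, 15, 16, 20, 21, 22, 23, 26, 27, 28, 29, 30, 31).

**Steps most likely to fail**

Step 21 (the proposed alkoxycarbonylative cyclisation; face selectivity at C22 and turnover with an aliphatic alcohol are untested). The fallback uses known chemistry and splits the step into an ionic ring closure and a separate carbonylation. It sets out from 32: iodoetherification (I2, NaHCO3, MeCN, 0 °C) gives (2S,4R)-4-[(2R,3R,5R)-5-(iodomethyl)-3,5-dimethyloxolan-2-yl]-3-oxopentan-2-yl benzoate F1. The C22 epimers are separated by chromatography, and the unwanted one is returned to 32 with zinc dust in ethanol. Light-induced radical alkoxycarbonylation of the primary iodide (Pd(PPh3)4 5 mol %, CO 20 atm, MeOH, Et3N, hν) then comes back to the route at 33.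

Step 20 (mismatched double stereodifferentiation: the lactate enolate must override the Felkin bias of 26). The fallback takes C20 out of the aldol. It sets out from 30: the same boron enolate 31 is added to achiral methacrolein, so only reagent control operates, giving (2S,4R,5S)-5-hydroxy-4,6-dimethyl-3-oxohept-6-en-2-yl benzoate F2. Still–Barrish hydroboration with 9-BBN (2.2 equiv, THF, 0 °C → rt; the first equivalent caps the hydroxyl) places boron on C21 and the C20 methyl anti to the C19 oxygen. This gives (2S,4R,5R,6R)-7-(9-borabicyclo[3.3.1]nonan-9-yl)-5-[(9-borabicyclo[3.3.1]nonan-9-yl)oxy]-4,6-dimethyl-3-oxoheptan-2-yl benzoate F3, which is not isolated. B-alkyl Suzuki–Miyaura coupling with 2-bromopropene (Pd(dppf)Cl2, K3PO4, DMF–H2O, rt) comes back to the route at 32.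

Step 29 (aqueous base in the presence of the unsaturated lactone and a hindered trisubstituted iodide). The fallback changes the order of assembly so that the lactone enters last under neutral Stille conditions. It sets out from 4 and 43.
- Hydroboration of 4 (pinacolborane 2.2 equiv, Cp2Zr(H)Cl cat.) gives (R,E)-2-methyl-5-(4,4,5,5-tetramethyl-1,3,2-dioxaborolan-2-yl)pent-4-en-1-ol F4.
- Suzuki–Miyaura coupling of F4 with 43 (Pd(dppf)Cl2, K3PO4, DMF–H2O, rt; no lactone present) gives (2R,4E,6E,8R,9R,10R)-10-[(2R,3R,5R)-3,5-dimethyl-5-[2-(triethylsilyloxy)ethyl]oxolan-2-yl]-2,6,8-trimethyl-9-(triethylsilyloxy)undeca-4,6-dien-1-ol F5.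
- Dess–Martin oxidation gives (2R,4E,6E,8R,9R,10R)-10-[(2R,3R,5R)-3,5-dimethyl-5-[2-(triethylsilyloxy)ethyl]oxolan-2-yl]-2,6,8-trimethyl-9-(triethylsilyloxy)undeca-4,6-dienal F6.
- Iodo-olefination with ylide 10 (made from 7 as in step 6) gives triethyl{2-[(2R,4R,5R)-5-[(2R,3R,4R,5E,7E,10R,11Z)-12-iodo-4,6,10-trimethyl-3-(triethylsilyloxy)tetradeca-5,7,11-trien-2-yl]-2,4-dimethyloxolan-2-yl]ethoxy}silane F7.
- Stille coupling of F7 with 22 (PdCl2(MeCN)2, DMF, rt) comes back to the route at 44.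

**Further compounds**
F1 | step 21 | (2S,4R)-4-[(2R,3R,5R)-5-(iodomethyl)-3,5-dimethyloxolan-2-yl]-3-oxopentan-2-yl benzoate | C[C@H](OC(=O)c1ccccc1)C(=O)[C@H](C)[C@@H]1O[C@@](C)(CI)C[C@H]1C
F2 | step 20 | (2S,4R,5S)-5-hydroxy-4,6-dimethyl-3-oxohept-6-en-2-yl benzoate | C[C@H](OC(=O)c1ccccc1)C(=O)[C@H](C)[C@H](O)C(C)=C
F3 | step 20 | (2S,4R,5R,6R)-7-(9-borabicyclo[3.3.1]nonan-9-yl)-5-[(9-borabicyclo[3.3.1]nonan-9-yl)oxy]-4,6-dimethyl-3-oxoheptan-2-yl benzoate | C[C@H](OC(=O)c1ccccc1)C(=O)[C@H](C)[C@H](OB1C2CCCC1CCC2)[C@H](C)CB1C2CCCC1CCC2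
F4 | step 29 | (R,E)-2-methyl-5-(4,4,5,5-tetramethyl-1,3,2-dioxaborolan-2-yl)pent-4-en-1-ol | C[C@@H](CO)C/C=C/B1OC(C)(C)C(C)(C)O1
F5 | step 29 | (2R,4E,6E,8R,9R,10R)-10-[(2R,3R,5R)-3,5-dimethyl-5-[2-(triethylsilyloxy)ethyl]oxolan-2-yl]-2,6,8-trimethyl-9-(triethylsilyloxy)undeca-4,6-dien-1-ol | OC[C@H](C)C/C=C/C(C)=C/[C@@H](C)[C@@H](O[Si](CC)(CC)CC)[C@H](C)[C@@H]1O[C@@](C)(CCO[Si](CC)(CC)CC)C[C@H]1C
F6 | step 29 | (2R,4E,6E,8R,9R,10R)-10-[(2R,3R,5R)-3,5-dimethyl-5-[2-(triethylsilyloxy)ethyl]oxolan-2-yl]-2,6,8-trimethyl-9-(triethylsilyloxy)undeca-4,6-dienal | O=C[C@H](C)C/C=C/C(C)=C/[C@@H](C)[C@@H](O[Si](CC)(CC)CC)[C@H](C)[C@@H]1O[C@@](C)(CCO[Si](CC)(CC)CC)C[C@H]1C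
F7 | step 29 | triethyl{2-[(2R,4R,5R)-5-[(2R,3R,4R,5E,7E,10R,11Z)-12-iodo-4,6,10-trimethyl-3-(triethylsilyloxy)tetradeca-5,7,11-trien-2-yl]-2,4-dimethyloxolan-2-yl]ethoxy}silane | CC/C(I)=C/[C@H](C)C/C=C/C(C)=C/[C@@H](C)[C@@H](O[Si](CC)(CC)CC)[C@H](C)[C@@H]1O[C@@](C)(CCO[Si](CC)(CC)CC)C[C@H]1C
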